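The heptane chain is cut at C3–C4. Carbinol carbons C3 and C5 flank the single methylene C4, between the guaiacyl ring on C1 and the syringyl ring on C7. Both C–O bonds can therefore be stored as C–B bonds of a 1,3-bis(boronic ester). In one operation an enantioenriched α-lithiated benzoate (guaiacyl ring, C1–C3) adds to the primary boron on C4 of a 1,2-bis(boronic ester) (C4–C7, syringyl ring). 1,2-Migration of C4 then forms C3–C4 and the C3–B stereocentre. The precursors are a silylated 3-arylpropyl triisopropylbenzoate and an (S)-4-arylbutane-1,2-diyl bis(pinacolboronate) from enantioselective diboration. Stereoretentive oxidation and desilylation deliver the syn-(3S,5R)-diol.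

Key step: step 9

Remark (numbering): the chain is numbered from C1 (bearing the guaiacyl ring) to C7 (bearing the syringyl ring); with this numbering the target SMILES reads (3S,5R), a syn-1,3-diol.

Remark (sense of induction): s-BuLi/(−)-sparteine is taken to remove the pro-S α-hydrogen of primary benzoates, so (+)-sparteine is required in step 9; for step 8 the ligand enantiomer is assigned by oxidising a sample of 14 to its 1,2-diol and correlating the configuration, and the antipodal ligand is used if the sense is opposite.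

Step 1
Reactants: 1 eugenol
Product: 2 (4-allyl-2-methoxyphenoxy)(tert-butyl)dimethylsilane
Conditions: TBSCl, imidazole, DMF, rt
Reagents that add atoms: tert-butyldimethylsilyl chloride, CC(C)(C)[Si](C)(C)Cl
Why: Imidazole-promoted O-silylation of a phenol, in which the allyl group is inert and no stereocentre is involved.

Step 2
Reactants: 2 (4-allyl-2-methoxyphenoxy)(tert-butyl)dimethylsilane
Product: 4 3-[4-(tert-butyldimethylsilyloxy)-3-methoxyphenyl]propan-1-ol, via trialkylborane 3 (not isolated)
Conditions: 9-BBN, THF, 0 °C → rt; then NaBO3·4H2O, THF/H2O, rt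
Reagents that add atoms: sodium perborate, [Na+].[Na+].O[B-]1(O)OO[B-](O)(O)OO1 (oxygen of 4); 9-BBN, B1C2CCCC1CCC2 (boron and ring of intermediate 3 only)
Why: Anti-Markovnikov hydroboration–oxidation, in which bulky 9-BBN places boron on the terminal carbon and the mild perborate oxidation spares the base-sensitive aryl silyl ether.

Step 3
Reactants: 4 3-[4-(tert-butyldimethylsilyloxy)-3-methoxyphenyl]propan-1-ol; 5 2,4,6-triisopropylbenzoyl chloride
Product: 6 3-[4-(tert-butyldimethylsilyloxy)-3-methoxyphenyl]propyl 2,4,6-triisopropylbenzoate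
Conditions: Et3N, DMAP (0.2 equiv), CH2Cl2, 0 °C → reflux
Reagents that add atoms: 2,4,6-triisopropylbenzoyl chloride 5, CC(C)c1cc(C(C)C)c(C(=O)Cl)c(C(C)C)c1
Why: DMAP-catalysed acylation of an unhindered primary alcohol, giving a hindered ester whose carbonyl later resists attack by s-BuLi.

Step 4
Reactants: 7 syringaldehyde
Product: 8 4-(tert-butyldimethylsilyloxy)-3,5-dimethoxybenzaldehyde
Conditions: TBSCl, imidazole, DMAP (cat.), DMF, rt
Reagents that add atoms: tert-butyldimethylsilyl chloride, CC(C)(C)[Si](C)(C)Cl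
Why: Imidazole-promoted O-silylation of a phenol that is acidified by the para-formyl group and remains reactive in DMF despite its two flanking methoxy groups.

Step 5
Reactants: 8 4-(tert-butyldimethylsilyloxy)-3,5-dimethoxybenzaldehyde
Product: 9 [4-(tert-butyldimethylsilyloxy)-3,5-dimethoxyphenyl]methanol
Conditions: NaBH4, THF/EtOH, 0 °C, short reaction time; aq NH4Cl
Reagents that add atoms: none
Why: Borohydride reduction of an aromatic aldehyde, kept cold and short so that alkoxide does not strip the aryl silyl ether.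

Step 6
Reactants: 9 [4-(tert-butyldimethylsilyloxy)-3,5-dimethoxyphenyl]methanol
Product: 10 4-(tert-butyldimethylsilyloxy)-3,5-dimethoxybenzyl bromide
Conditions: CBr4, PPh3, CH2Cl2, 0 °C; short silica plug, used at once
Reagents that add atoms: carbon tetrabromide, BrC(Br)(Br)Br
Why: Appel reaction, which converts the primary benzylic alcohol through its alkoxyphosphonium salt by SN2 under neutral conditions, avoiding acid that would ionise the electron-rich benzylic position.

Step 7
Reactants: 10 4-(tert-butyldimethylsilyloxy)-3,5-dimethoxybenzyl bromide; 11 allylmagnesium bromide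
Product: 12 4-[4-(tert-butyldimethylsilyloxy)-3,5-dimethoxyphenyl]but-1-ene
Conditions: allylMgBr (1.0 M in Et2O, 1.5 equiv), THF, 0 °C → rt
Reagents that add atoms: allylmagnesium bromide 11, C=CC[Mg]Br
Why: Uncatalysed substitution of a reactive benzylic bromide by an allyl Grignard reagent, a coupling that aryl silyl and methyl ethers tolerate at this temperature.

Step 8
Reactants: 12 4-[4-(tert-butyldimethylsilyloxy)-3,5-dimethoxyphenyl]but-1-ene; 13 bis(pinacolato)diboron
Product: 14 (S)-2,2'-{4-[4-(tert-butyldimethylsilyloxy)-3,5-dimethoxyphenyl]butane-1,2-diyl}bis(4,4,5,5-tetramethyl-1,3,2-dioxaborolane)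
Conditions: Pt(dba)3 (1 mol %), 3,5-diisopropylphenyl-TADDOL phenylphosphonite (1.2 mol %, enantiomer per remark), 13 (1.05 equiv), THF, 80 °C, 30 min; then 12, 60 °C
Reagents that add atoms: bis(pinacolato)diboron 13, CC1(C)OB(OC1(C)C)B1OC(C)(C)C(C)(C)O1
Why: Pt(0)-catalysed enantioselective syn-1,2-diboration of a monosubstituted alkene, in which B–B oxidative addition, ligand-controlled insertion of the alkene into Pt–B and reductive elimination set the C5–B centre as (S).

Step 9
Reactants: 6 3-[4-(tert-butyldimethylsilyloxy)-3-methoxyphenyl]propyl 2,4,6-triisopropylbenzoate; 14 (S)-2,2'-{4-[4-(tert-butyldimethylsilyloxy)-3,5-dimethoxyphenyl]butane-1,2-diyl}bis(4,4,5,5-tetramethyl-1,3,2-dioxaborolane)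
Product: 17 (3S,5R)-1-[4-(tert-butyldimethylsilyloxy)-3-methoxyphenyl]-7-[4-(tert-butyldimethylsilyloxy)-3,5-dimethoxyphenyl]heptane-3,5-diyl bis(pinacolboronate), via lithiated benzoate 15 (not isolated), via boronate complex 16 (not isolated)
Conditions: 6 (1.3 equiv), (+)-sparteine (1.3 equiv), s-BuLi (1.2 equiv), Et2O, −78 °C, 5 h; 14 (1.0 equiv) in Et2O, −78 °C, 2 h; then rt → 35 °C, 16 h; aq NH4Cl
Reagents that add atoms: s-BuLi, CCC(C)[Li] (lithium of intermediates 15 and 16 only; no atom in 17)
Why: Lithiation–borylation (a reagent-controlled, Matteson-type homologation): s-BuLi/(+)-sparteine removes the pro-R α-hydrogen of the primary, unbranched benzoate 6 under direction by the ester carbonyl, and the configurationally stable (R)-carbenoid 15 adds to boron with retention to give boronate complex 16. On warming, C4 migrates from boron to C3 antiperiplanar to the departing triisopropylbenzoate, with inversion at C3, which forms the C3–C4 bond and the (3S) C–B centre in the same event. The closest known reaction type is the homologation of 1,2-bis(boronic esters) at the primary boron with lithiated benzoates or carbamates to give 1,3-bis(boronic esters). No ring is closed; the one new stereocentre, C3, is controlled only by the diamine and the stereospecific shift, whereas C5 is carried unchanged from step 8, so the syn array results from pairing (+)-sparteine with (S)-14. The selectivity needed is site selectivity between the two Bpin groups, and it is secured sterically: the boron on the CH2 group C4 is open, the boron on the branched C5 is shielded, s-BuLi is kept below the amount of 6, and the carbenoid is used in only slight excess, so that neither free s-BuLi nor a second carbenoid reaches boron. The aryl silyl and methyl ethers should survive because carbonyl-directed α-deprotonation at −78 °C in Et2O outruns ring lithiation, and any minor enantiomer of either partner should end up mainly as the anti diastereomer, removable by chromatography at 17 or 18.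

Step 10
Reactants: 17 (3S,5R)-bis(pinacolboronate)
Product: 18 (3S,5R)-1-[4-(tert-butyldimethylsilyloxy)-3-methoxyphenyl]-7-[4-(tert-butyldimethylsilyloxy)-3,5-dimethoxyphenyl]heptane-3,5-diol
Conditions: NaBO3·4H2O (excess), THF/H2O 1:1, rt
Reagents that add atoms: sodium perborate, [Na+].[Na+].O[B-]1(O)OO[B-](O)(O)OO1
Why: Stereoretentive oxidation of both secondary C–B bonds (peroxide adds to boron, carbon shifts to oxygen with retention), run with mild perborate rather than hydroxide/peroxide to keep the aryl silyl ethers and so shield the electron-rich phenols from the oxidant.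

Step 11
Reactants: 18 (3S,5R)-bis-silylated diol
Product: 19 (3S,5R)-1-(4-hydroxy-3-methoxyphenyl)-7-(4-hydroxy-3,5-dimethoxyphenyl)heptane-3,5-diol (CNP0317264.2)
Conditions: TBAF (2.4 equiv), AcOH (2.4 equiv), THF, 0 °C, under Ar
Reagents that add atoms: none
Why: Fluoride-induced cleavage of the two aryl silyl ethers, driven by Si–F bond formation and buffered by acetic acid so that the phenoxides are protonated at once and not air-oxidised, with the carbinol centres untouched.

Compound list
1 | eugenol (4-allyl-2-methoxyphenol) | C=CCc1ccc(O)c(OC)c1 | starting material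
2 | (4-allyl-2-methoxyphenoxy)(tert-butyl)dimethylsilane | C=CCc1ccc(O[Si](C)(C)C(C)(C)C)c(OC)c1 | intermediate
3 | trialkylborane: B-{3-[4-(tert-butyldimethylsilyloxy)-3-methoxyphenyl]propyl}-9-borabicyclo[3.3.1]nonane (not isolated) | COc1cc(CCCB2C3CCCC2CCC3)ccc1O[Si](C)(C)C(C)(C)C | intermediate
4 | 3-[4-(tert-butyldimethylsilyloxy)-3-methoxyphenyl]propan-1-ol | COc1cc(CCCO)ccc1O[Si](C)(C)C(C)(C)C | intermediate
5 | 2,4,6-triisopropylbenzoyl chloride | CC(C)c1cc(C(C)C)c(C(=O)Cl)c(C(C)C)c1 | starting material
6 | 3-[4-(tert-butyldimethylsilyloxy)-3-methoxyphenyl]propyl 2,4,6-triisopropylbenzoate | COc1cc(CCCOC(=O)c2c(C(C)C)cc(C(C)C)cc2C(C)C)ccc1O[Si](C)(C)C(C)(C)C | intermediate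
7 | syringaldehyde | COc1cc(C=O)cc(OC)c1O | starting material
8 | 4-(tert-butyldimethylsilyloxy)-3,5-dimethoxybenzaldehyde | COc1cc(C=O)cc(OC)c1O[Si](C)(C)C(C)(C)C | intermediate
9 | [4-(tert-butyldimethylsilyloxy)-3,5-dimethoxyphenyl]methanol | COc1cc(CO)cc(OC)c1O[Si](C)(C)C(C)(C)C | intermediate
10 | 4-(tert-butyldimethylsilyloxy)-3,5-dimethoxybenzyl bromide | COc1cc(CBr)cc(OC)c1O[Si](C)(C)C(C)(C)C | intermediate
11 | allylmagnesium bromide | C=CC[Mg]Br | starting material
12 | 4-[4-(tert-butyldimethylsilyloxy)-3,5-dimethoxyphenyl]but-1-ene | C=CCCc1cc(OC)c(O[Si](C)(C)C(C)(C)C)c(OC)c1 | intermediate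
13 | bis(pinacolato)diboron | CC1(C)OB(OC1(C)C)B1OC(C)(C)C(C)(C)O1 | starting material
14 | (S)-2,2'-{4-[4-(tert-butyldimethylsilyloxy)-3,5-dimethoxyphenyl]butane-1,2-diyl}bis(4,4,5,5-tetramethyl-1,3,2-dioxaborolane) | CC1(C)OB(C[C@H](B2OC(C)(C)C(C)(C)O2)CCc2cc(OC)c(O[Si](C)(C)C(C)(C)C)c(OC)c2)OC1(C)C | intermediate
15 | lithiated benzoate: (R)-1-lithio-3-[4-(tert-butyldimethylsilyloxy)-3-methoxyphenyl]propyl 2,4,6-triisopropylbenzoate, present as its (+)-sparteine complex, drawn without the diamine (not isolated) | COc1cc(CC[C@@H]([Li])OC(=O)c2c(C(C)C)cc(C(C)C)cc2C(C)C)ccc1O[Si](C)(C)C(C)(C)C | intermediate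
16 | boronate complex: lithium salt in which the former primary Bpin carries C4 and the (R)-configured C3 bearing the triisopropylbenzoyloxy group, C5–Bpin unchanged (not isolated) | [Li+].COc1cc(CC[C@H](OC(=O)c2c(C(C)C)cc(C(C)C)cc2C(C)C)[B-]2(OC(C)(C)C(C)(C)O2)C[C@H](B2OC(C)(C)C(C)(C)O2)CCc2cc(OC)c(O[Si](C)(C)C(C)(C)C)c(OC)c2)ccc1O[Si](C)(C)C(C)(C)C | intermediate
17 | (3S,5R)-1-[4-(tert-butyldimethylsilyloxy)-3-methoxyphenyl]-7-[4-(tert-butyldimethylsilyloxy)-3,5-dimethoxyphenyl]heptane-3,5-diyl bis(pinacolboronate) | COc1cc(CC[C@H](B2OC(C)(C)C(C)(C)O2)C[C@H](B2OC(C)(C)C(C)(C)O2)CCc2cc(OC)c(O[Si](C)(C)C(C)(C)C)c(OC)c2)ccc1O[Si](C)(C)C(C)(C)C | intermediate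
18 | (3S,5R)-1-[4-(tert-butyldimethylsilyloxy)-3-methoxyphenyl]-7-[4-(tert-butyldimethylsilyloxy)-3,5-dimethoxyphenyl]heptane-3,5-diol | COc1cc(CC[C@H](O)C[C@H](O)CCc2cc(OC)c(O[Si](C)(C)C(C)(C)C)c(OC)c2)ccc1O[Si](C)(C)C(C)(C)C | intermediate
19 | (3S,5R)-1-(4-hydroxy-3-methoxyphenyl)-7-(4-hydroxy-3,5-dimethoxyphenyl)heptane-3,5-diol | COc1cc(CC[C@H](O)C[C@H](O)CCc2cc(OC)c(O)c(OC)c2)ccc1O | target

Total step count: 11. Longest linear sequence: 8 steps (steps 4–8, then 9–11, from syringaldehyde).

Steps most likely to fail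

Risk 1, step 9. The long deprotonation of 6 may be incomplete or accompanied by ring lithiation next to the methoxy or silyloxy group. The carbenoid may add to both boron atoms. The migration may be sluggish or diverted to oxygen migration. The fallback uses no boron homologation. It relies on an epoxide–dithiane union followed by a chelate-controlled syn reduction, sets out from 14 and 4, and comes back at 18. Compound 14 is oxidised with sodium perborate to (R)-4-[4-(tert-butyldimethylsilyloxy)-3,5-dimethoxyphenyl]butane-1,2-diol F1. NaH/N-tosylimidazole in THF closes F1 through the primary sulfonate to the terminal (R)-epoxide F2, without touching the C5–O bond. In parallel, 4 is oxidised with Dess–Martin periodinane to the aldehyde F3, which propane-1,3-dithiol and BF3·OEt2 convert into the dithiane F4. F4 is deprotonated with n-BuLi in THF and opens F2 at its terminal carbon C4 (Corey–Seebach umpolung) to give the hydroxy dithiane F5. MeI/CaCO3 in aqueous MeCN unmasks the (5R)-β-hydroxy ketone F6. Narasaka–Prasad reduction (Et2BOMe, NaBH4, THF/MeOH, −78 °C) should then give the syn-diol 18, with C3 set by C5 through the six-membered boron chelate.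

Risk 2, step 8. Facial selectivity in the insertion of an unbranched terminal alkene may be insufficient, or traces of bromide or phosphorus residues from steps 6 and 7 may deactivate the platinum catalyst. The fallback is a unidirectional lithiation–borylation of diborylmethane that sets out from 12 and comes back at 14. Lemieux–Johnson cleavage of 12 (OsO4 cat., NaIO4, 2,6-lutidine, dioxane/H2O) gives the aldehyde F7. NaBH4 reduces F7 to the alcohol F8, and acylation with 5 (Et3N, DMAP) gives the benzoate F9. s-BuLi/(−)-sparteine in Et2O at −78 °C should give the (S)-lithiated benzoate F10. F10 adds to one boron of commercial bis[(pinacolato)boryl]methane to form the boronate complex F11. On warming, the CH2Bpin group migrates with inversion and gives (S)-14, so C5 is set by the diamine instead of the platinum ligand.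

Risk 3, step 6. The very electron-rich benzylic bromide may ionise during isolation, with self-alkylation of the activated ring or loss of the silyl group through a quinone-methide pathway. Reductive dimerisation may follow in step 7. The fallback, carbonyl allylation followed by ionic deoxygenation, avoids any benzylic halide; it sets out from 8 and comes back at 12. Addition of 11 to aldehyde 8 in THF at −78 °C gives the racemic homoallylic benzylic alcohol F12. Et3SiH with trifluoroacetic acid in CH2Cl2 at low temperature should reduce F12 through the stabilised benzylic cation to 12, leaving the isolated terminal alkene and the acid-tolerant aryl silyl ether in place.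

Further compounds
F1 | step 9 | (R)-4-[4-(tert-butyldimethylsilyloxy)-3,5-dimethoxyphenyl]butane-1,2-diol | OC[C@H](O)CCc1cc(OC)c(O[Si](C)(C)C(C)(C)C)c(OC)c1
F2 | step 9 | (R)-2-{2-[4-(tert-butyldimethylsilyloxy)-3,5-dimethoxyphenyl]ethyl}oxirane | C1O[C@@H]1CCc1cc(OC)c(O[Si](C)(C)C(C)(C)C)c(OC)c1
F3 | step 9 | 3-[4-(tert-butyldimethylsilyloxy)-3-methoxyphenyl]propanal | COc1cc(CCC=O)ccc1O[Si](C)(C)C(C)(C)C
F4 | step 9 | 2-{2-[4-(tert-butyldimethylsilyloxy)-3-methoxyphenyl]ethyl}-1,3-dithiane | COc1cc(CCC2SCCCS2)ccc1O[Si](C)(C)C(C)(C)C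
F5 | step 9 | (R)-1-(2-{2-[4-(tert-butyldimethylsilyloxy)-3-methoxyphenyl]ethyl}-1,3-dithian-2-yl)-4-[4-(tert-butyldimethylsilyloxy)-3,5-dimethoxyphenyl]butan-2-ol | COc1cc(CCC2(C[C@H](O)CCc3cc(OC)c(O[Si](C)(C)C(C)(C)C)c(OC)c3)SCCCS2)ccc1O[Si](C)(C)C(C)(C)C
F6 | step 9 | (5R)-1-[4-(tert-butyldimethylsilyloxy)-3-methoxyphenyl]-7-[4-(tert-butyldimethylsilyloxy)-3,5-dimethoxyphenyl]-5-hydroxyheptan-3-one | COc1cc(CCC(=O)C[C@H](O)CCc2cc(OC)c(O[Si](C)(C)C(C)(C)C)c(OC)c2)ccc1O[Si](C)(C)C(C)(C)C
F7 | step 8 | 3-[4-(tert-butyldimethylsilyloxy)-3,5-dimethoxyphenyl]propanal | COc1cc(CCC=O)cc(OC)c1O[Si](C)(C)C(C)(C)C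
F8 | step 8 | 3-[4-(tert-butyldimethylsilyloxy)-3,5-dimethoxyphenyl]propan-1-ol | COc1cc(CCCO)cc(OC)c1O[Si](C)(C)C(C)(C)C
F9 | step 8 | 3-[4-(tert-butyldimethylsilyloxy)-3,5-dimethoxyphenyl]propyl 2,4,6-triisopropylbenzoate | COc1cc(CCCOC(=O)c2c(C(C)C)cc(C(C)C)cc2C(C)C)cc(OC)c1O[Si](C)(C)C(C)(C)C
F10 | step 8 | (S)-1-lithio-3-[4-(tert-butyldimethylsilyloxy)-3,5-dimethoxyphenyl]propyl 2,4,6-triisopropylbenzoate, (−)-sparteine complex (drawn without the diamine) | COc1cc(CC[C@H]([Li])OC(=O)c2c(C(C)C)cc(C(C)C)cc2C(C)C)cc(OC)c1O[Si](C)(C)C(C)(C)C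
F11 | step 8 | lithium boronate complex of F10 with one boron of bis[(pinacolato)boryl]methane | [Li+].COc1cc(CC[C@@H](OC(=O)c2c(C(C)C)cc(C(C)C)cc2C(C)C)[B-]2(OC(C)(C)C(C)(C)O2)CB2OC(C)(C)C(C)(C)O2)cc(OC)c1O[Si](C)(C)C(C)(C)C
F12 | step 6 | rac-1-[4-(tert-butyldimethylsilyloxy)-3,5-dimethoxyphenyl]but-3-en-1-ol | C=CCC(O)c1cc(OC)c(O[Si](C)(C)C(C)(C)C)c(OC)c1
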